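**Plan**

1. Cuts: the target is read as two copies of one trans-fused 2,2,5a-trimethylperhydro-1-benzoxepine (left: C3–OH, C7=CH2; right, primed: C3′=O, C7′(Me)OAc) joined C6–CH2–CH2–C6′. In each half the ring bonds O1–C2 and C5a–C6 are cut (back to a 1,5-diepoxide and a C6=C7 enol silane), and the bridge CH2–CH2 bond is cut (back to a vinyl ketone).
2. Enabling feature: in both six-membered rings the bridge-bearing C6 is α to C7, and C7 is reachable from a ketone (C7=CH2 by methylenation, C7′(Me)OAc by methyl addition). The bridge CH2–CH2 bond is therefore the β,γ bond of a C7 ketone, so one conjugate addition to an acyclic diepoxy vinyl ketone (7) makes that bond and leaves the regiodefined C6=C7 enol silane that terminates the epoxide cascade.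
3. Forward: 7 (three steps from geranyl bromide) is used twice. Round 1 (thiolate addition, cascade, methylenation) gives the left bicycle, oxepane first and cyclohexane second. Round 2 turns its C–S bond into a cuprate, adds it to a second 7, and closes the right oxepane and then the right cyclohexane on the union product.
4. Stereochemistry: one Shi epoxidation sets three S epoxide carbons per half. C3 and C9a keep their epoxide C–O bonds, C5a forms by anti opening (trans fusion), C6/C6′ are set by equilibration α to the C7 ketone (bridge equatorial, cis to the C5a methyl), and C7′ by equatorial methyl addition opposite the axial C5a′ methyl.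
5. The two carbinol oxygens are told apart by timing: cascade 1 leaves C3–OTBS, cascade 2 leaves C3′–OTMS, and only the latter is freed and oxidised.
6. Endgame: methyl addition at C7′, oxidation at C3′, acetylation of the tertiary alcohol, desilylation.

Key step: step 8

Remark on locants: ring compounds carry 1-benzoxepine locants (O1, C2 gem-dimethyl, C3, C5a angular methyl, C6 bridge-bearing CH, C7, C9a O–CH); the ketone/acetate half is primed. Dodecane C1, C2, C3, C6, C7, C10, C11 of 7 become bridge CH2, C6, C7, C9a, C5a, C3, C2 of a ring.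

Assumption: the three epoxide carbons needed are all S, which calls for the L-fructose-derived enantiomer of the Shi ketone (the common D-fructose-derived ketone leads to the R series).

Step 1
Reactants: 1 geranyl bromide; 2 N-methoxy-N-methylacetamide
Product: 4 Weinreb amide (4E)-N-methoxy-N,5,9-trimethyldeca-4,8-dienamide, via lithium enolate 3 (not isolated)
Conditions: LDA, THF, −78 °C; then 1, −78 → −20 °C
Reagents that add atoms: none
Why: SN2 alkylation of the Weinreb acetamide lithium enolate by the primary allylic bromide should give the chain-extended amide with the E alkene untouched; no stereocentre is formed.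

Step 2
Reactants: 4 Weinreb amide
Product: 5 (S,S,S)-diepoxy Weinreb amide
Conditions: L-fructose-derived Shi ketone (0.3 equiv per alkene), Oxone, K2CO3, Bu4NHSO4, Na2B4O7/Na2EDTA buffer, MeCN/DMM/H2O, 0 °C
Reagents that add atoms: Oxone (potassium peroxymonosulfate), [K+].[O-]S(=O)(=O)OO
Why: Shi asymmetric epoxidation, in which the chiral dioxirane should deliver oxygen to the same face of both trisubstituted alkenes through the spiro transition state, so that catalyst control sets the three epoxide carbons (all S) independently of one another.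

Step 3
Reactants: 5 (S,S,S)-diepoxy Weinreb amide
Product: 7 diepoxy vinyl ketone (6S,7S,10S)-6,7:10,11-diepoxy-7,11-dimethyldodec-1-en-3-one, via magnesium hemiaminal 6 (not isolated)
Conditions: CH2=CHMgBr, THF, −78 → 0 °C; inverse quench into cold aq. citric acid; BHT, used at once
Reagents that add atoms: vinylmagnesium bromide, C=C[Mg]Br
Why: Weinreb ketone synthesis, in which the chelated tetrahedral intermediate should stop at mono-addition, the trisubstituted epoxides are inert to the Grignard reagent at low temperature, and the acidic inverse quench keeps the liberated amine from adding to the vinyl ketone; no stereocentre is touched.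

Step 4
Reactants: 7 diepoxy vinyl ketone
Product: 9 1-phenylthio C2=C3 TBS enol ether of 7 (E/Z mixture), via lithium thio-enolate 8 (not isolated)
Conditions: PhSLi (1.0 M in THF), THF, −78 °C; then TBSCl, DMPU, −78 → 0 °C; Et3N/pentane work-up
Reagents that add atoms: lithium thiophenoxide, [Li+].[S-]c1ccccc1; tert-butyldimethylsilyl chloride, CC(C)(C)[Si](C)(C)Cl
Why: Tandem thia-Michael addition/enolate O-silylation should place the enol double bond regiospecifically between C2 and C3, any retro-addition being returned to the same enol ether through PhS–TBS, and the enol geometry is irrelevant because the carbon it creates is equilibrated in step 5.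

Step 5
Reactants: 9 1-phenylthio C2=C3 TBS enol ether of 7
Product: 11 left bicyclic ketone (C3–OTBS; C6–CH2SPh equatorial; C7=O), via C6-epimer mixture 10 (not isolated)
Conditions: TBSOTf (0.3 equiv), 2,6-di-tert-butyl-4-methylpyridine, CH2Cl2, −78 °C; Et3N; then PhSH (5 mol %), Et3N, CH2Cl2, rt
Reagents that add atoms: none
Why: Silyl-triflate-promoted tandem oxa-/carbacyclisation of a 1,5-diepoxide terminated by an enol silane, in which endo attack of the internal epoxide oxygen at the tertiary CMe2 carbon closes the oxepane (C3 and C9a keep their S C–O bonds), anti attack of the enol silane on the tertiary epoxonium carbon closes the cyclohexane (C5a by inversion, hence trans fusion), the enol silyl group is relayed to O3 through regenerated TBSOTf, and thiol/amine equilibration α to the ketone funnels C6 to the equatorial epimer cis to the C5a methyl.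

Step 6
Reactants: 11 left bicyclic ketone
Product: 12 left bicyclic exo-methylene sulfide
Conditions: Zn, CH2Br2, TiCl4 (preformed reagent), THF/CH2Cl2, 0 °C → rt
Reagents that add atoms: dibromomethane, BrCBr
Why: Takai–Lombardo methylenation is non-basic, so the hindered α-branched ketone should give the exocyclic alkene without β-elimination of thiophenoxide or epimerisation at C6 (the change of descriptor from 6S to 6R reflects CIP priorities only).

Step 7
Reactants: 12 left bicyclic exo-methylene sulfide; 7 diepoxy vinyl ketone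
Product: 15 union product as C2=C3 TMS enol ether (E/Z mixture), via alkyllithium 13 (not isolated), via phenylthio cuprate 14 (not isolated)
Conditions: LiDBB (2.1 equiv), THF, −78 °C; CuBr·SMe2, −78 → −50 °C; TMSCl then 7, −78 °C; Et3N, pentane, filtration through Florisil
Reagents that add atoms: chlorotrimethylsilane, C[Si](C)(C)Cl
Why: Reductive lithiation of the primary C–S bond gives the alkyllithium together with PhSLi, which with CuBr form the mixed alkyl(phenylthio)cuprate, and its silyl-chloride-accelerated conjugate addition to the vinyl ketone should form the bridge CH2–CH2 bond and trap the enolate regiospecifically as the C2=C3 silyl enol ether; the homoallylic organometallic has no β leaving group, the epoxides, silyl ether and alkene are inert at −78 °C, and no stereocentre is formed.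

Step 8
Reactants: 15 union product as C2=C3 TMS enol ether
Product: 17 tetracyclic hydroxy ketone (C3–OTBS; C3′–OH; C7′=O), via TMS ether 16 (not isolated)
Conditions: TMSOTf (0.3 equiv), 2,6-di-tert-butyl-4-methylpyridine, CH2Cl2, −78 °C; Et3N; then K2CO3, MeOH, 0 °C → rt
Reagents that add atoms: none
Why: TMSOTf silylates the terminal epoxide oxygen, the neighbouring epoxide oxygen opens it at the tertiary CMe2 carbon (C2′) to a bicyclic epoxonium ion, C6′ of the tethered enol silane attacks the tertiary epoxonium carbon (C5a′), and loss of TMSOTf from the silyloxocarbenium ion gives the C7′ ketone and turns the promoter over, after which K2CO3/MeOH frees O3′ and equilibrates C6′. The closest known reaction type is the silyl-triflate-promoted tandem oxa-/carbacyclisation of 1,5-diepoxides terminated by enol silanes, the same reaction as step 5. The oxepane closes by endo opening of the activated epoxide (O1′–C2′, 7-endo with respect to the final ring) and the cyclohexane by 6-(enolendo) endo opening of the epoxonium ion at C5a′ through a chair-like transition state. C3′ and C9a′ keep their epoxide C–O bonds (S, S), C5a′ forms with inversion anti to the departing oxygen, which with the E-derived epoxide fixes the trans fusion, and C6′ is set thermodynamically (bridge equatorial) whatever the enol geometry of 15. The step needs endo rather than exo opening of the terminal epoxide, secured by its gem-dimethyl (SN1-like) carbon in a non-nucleophilic triflate medium, and C- rather than O-alkylation, secured by the silyl enol ether, while the left-half alkene, silyl ether and ring oxygen are too remote from the cationic centre to close a common ring. The step also leaves O3′ as a labile TMS ether beside the robust O3 TBS ether, which is what later lets C3′ alone be oxidised.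

Step 9
Reactants: 17 tetracyclic hydroxy ketone
Product: 18 tetracyclic diol (C7′ methyl carbinol with axial OH)
Conditions: MeMgBr (5 equiv), LaCl3·2LiCl (0.5 equiv), THF, −20 → 0 °C
Reagents that add atoms: methylmagnesium bromide, C[Mg]Br
Why: Lanthanide-assisted Grignard 1,2-addition, in which axial approach to C7′ is blocked by the syn-axial C5a′ methyl, so methyl should enter equatorially and leave the new hydroxyl axial, cis to that methyl and to the bridge (7′R), the free C3′ hydroxyl only consuming one equivalent of reagent.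

Step 10
Reactants: 18 tetracyclic diol
Product: 19 tetracyclic keto alcohol (C3′=O; C7′–OH)
Conditions: Dess–Martin periodinane, NaHCO3, CH2Cl2, 0 °C → rt
Reagents that add atoms: none
Why: Dess–Martin oxidation can act only on the secondary C3′ hydroxyl, the tertiary C7′ hydroxyl and the silylated O3 being unreactive, so the oxepanone should form without touching a stereocentre.

Step 11
Reactants: 19 tetracyclic keto alcohol
Product: 20 TBS ether of the target
Conditions: Ac2O, DMAP (2 equiv), Et3N, CH2Cl2, 40 °C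
Reagents that add atoms: acetic anhydride, CC(=O)OC(C)=O
Why: DMAP-catalysed (Steglich-type) acylation through the N-acetylpyridinium ion should acetylate the only free hydroxyl, the hindered tertiary one, with retention at C7′ because its C–O bond is not broken.

Step 12
Reactants: 20 TBS ether of the target
Product: 21 target CNP0148623.1
Conditions: HF·pyridine, pyridine, THF, 0 °C → rt
Reagents that add atoms: none
Why: Fluoride-mediated desilylation should cleave the secondary TBS ether while the tertiary acetate, the ketone and the exocyclic alkene are stable to buffered HF·pyridine; no stereocentre is affected.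

**Compound list**

1 | geranyl bromide, (2E)-1-bromo-3,7-dimethylocta-2,6-diene | CC(C)=CCC/C(C)=C/CBr | starting material
2 | N-methoxy-N-methylacetamide | CC(=O)N(C)OC | starting material
3 | lithium enolate of 2 (not isolated) | C=C(O[Li])N(C)OC | intermediate
4 | (4E)-N-methoxy-N,5,9-trimethyldeca-4,8-dienamide | CON(C)C(=O)CC/C=C(\C)CCC=C(C)C | intermediate
5 | N-methoxy-N-methyl-3-[(2S,3S)-3-{2-[(2S)-3,3-dimethyloxiran-2-yl]ethyl}-3-methyloxiran-2-yl]propanamide | CON(C)C(=O)CC[C@@H]1O[C@@]1(C)CC[C@@H]1OC1(C)C | intermediate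
6 | bromomagnesium hemiaminal from 5 and vinylmagnesium bromide (not isolated) | C=CC(O[Mg]Br)(N(C)OC)CC[C@@H]1O[C@@]1(C)CC[C@@H]1OC1(C)C | intermediate
7 | (6S,7S,10S)-6,7:10,11-diepoxy-7,11-dimethyldodec-1-en-3-one | C=CC(=O)CC[C@@H]1O[C@@]1(C)CC[C@@H]1OC1(C)C | intermediate
8 | lithium enolate of the thiophenoxide adduct of 7 (not isolated) | [Li+].[O-]C(=CCSc1ccccc1)CC[C@@H]1O[C@@]1(C)CC[C@@H]1OC1(C)C | intermediate
9 | tert-butyl{[(6S,7S,10S)-6,7:10,11-diepoxy-7,11-dimethyl-1-(phenylsulfanyl)dodec-2-en-3-yl]oxy}dimethylsilane (E/Z mixture) | CC(C)(C)[Si](C)(C)OC(=CCSc1ccccc1)CC[C@@H]1O[C@@]1(C)CC[C@@H]1OC1(C)C | intermediate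
10 | (3S,5aS,9aS)-3-[(tert-butyldimethylsilyl)oxy]-2,2,5a-trimethyl-6-[(phenylsulfanyl)methyl]perhydro-1-benzoxepin-7-one, mixture of C6 epimers (not isolated) | O=C1CC[C@@H]2OC(C)(C)[C@@H](O[Si](C)(C)C(C)(C)C)CC[C@@]2(C)C1CSc1ccccc1 | intermediate
11 | (3S,5aS,6S,9aS)-3-[(tert-butyldimethylsilyl)oxy]-2,2,5a-trimethyl-6-[(phenylsulfanyl)methyl]perhydro-1-benzoxepin-7-one | O=C1CC[C@@H]2OC(C)(C)[C@@H](O[Si](C)(C)C(C)(C)C)CC[C@@]2(C)[C@@H]1CSc1ccccc1 | intermediate
12 | tert-butyldimethyl{[(3S,5aS,6R,9aS)-2,2,5a-trimethyl-7-methylidene-6-[(phenylsulfanyl)methyl]perhydro-1-benzoxepin-3-yl]oxy}silane | C=C1CC[C@@H]2OC(C)(C)[C@@H](O[Si](C)(C)C(C)(C)C)CC[C@@]2(C)[C@@H]1CSc1ccccc1 | intermediate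
13 | primary alkyllithium from C–S cleavage of 12 (C6–CH2Li; not isolated) | C=C1CC[C@@H]2OC(C)(C)[C@@H](O[Si](C)(C)C(C)(C)C)CC[C@@]2(C)[C@@H]1C[Li] | intermediate
14 | lithium alkyl(phenylthio)cuprate from 13, PhSLi and CuBr (not isolated) | [Li+].C=C1CC[C@@H]2OC(C)(C)[C@@H](O[Si](C)(C)C(C)(C)C)CC[C@@]2(C)[C@@H]1C[Cu-]Sc1ccccc1 | intermediate
15 | {[(6S,7S,10S)-1-{[(3S,5aS,6R,9aS)-3-[(tert-butyldimethylsilyl)oxy]-2,2,5a-trimethyl-7-methylideneperhydro-1-benzoxepin-6-yl]methyl}-6,7:10,11-diepoxy-7,11-dimethyldodec-2-en-3-yl]oxy}trimethylsilane (E/Z mixture) | C=C1CC[C@@H]2OC(C)(C)[C@@H](O[Si](C)(C)C(C)(C)C)CC[C@@]2(C)[C@@H]1CCC=C(O[Si](C)(C)C)CC[C@@H]1O[C@@]1(C)CC[C@@H]1OC1(C)C | intermediate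
16 | C3′-O-trimethylsilyl ether of 17, mixture of C6′ epimers (not isolated) | C=C1CC[C@@H]2OC(C)(C)[C@@H](O[Si](C)(C)C(C)(C)C)CC[C@@]2(C)[C@@H]1CCC1[C@]2(C)CC[C@H](O[Si](C)(C)C)C(C)(C)O[C@H]2CCC1=O | intermediate
17 | (3S,5aS,6S,9aS)-6-{2-[(3S,5aS,6R,9aS)-3-[(tert-butyldimethylsilyl)oxy]-2,2,5a-trimethyl-7-methylideneperhydro-1-benzoxepin-6-yl]ethyl}-3-hydroxy-2,2,5a-trimethylperhydro-1-benzoxepin-7-one | C=C1CC[C@@H]2OC(C)(C)[C@@H](O[Si](C)(C)C(C)(C)C)CC[C@@]2(C)[C@@H]1CC[C@H]1[C@]2(C)CC[C@H](O)C(C)(C)O[C@H]2CCC1=O | intermediate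
18 | (3S,5aS,6S,7R,9aS)-6-{2-[(3S,5aS,6R,9aS)-3-[(tert-butyldimethylsilyl)oxy]-2,2,5a-trimethyl-7-methylideneperhydro-1-benzoxepin-6-yl]ethyl}-2,2,5a,7-tetramethylperhydro-1-benzoxepine-3,7-diol | C=C1CC[C@@H]2OC(C)(C)[C@@H](O[Si](C)(C)C(C)(C)C)CC[C@@]2(C)[C@@H]1CC[C@H]1[C@]2(C)CC[C@H](O)C(C)(C)O[C@H]2CC[C@@]1(C)O | intermediate
19 | (5aS,6S,7R,9aS)-6-{2-[(3S,5aS,6R,9aS)-3-[(tert-butyldimethylsilyl)oxy]-2,2,5a-trimethyl-7-methylideneperhydro-1-benzoxepin-6-yl]ethyl}-7-hydroxy-2,2,5a,7-tetramethylperhydro-1-benzoxepin-3-one | C=C1CC[C@@H]2OC(C)(C)[C@@H](O[Si](C)(C)C(C)(C)C)CC[C@@]2(C)[C@@H]1CC[C@H]1[C@]2(C)CCC(=O)C(C)(C)O[C@H]2CC[C@@]1(C)O | intermediate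
20 | (5aS,6S,7R,9aS)-6-{2-[(3S,5aS,6R,9aS)-3-[(tert-butyldimethylsilyl)oxy]-2,2,5a-trimethyl-7-methylideneperhydro-1-benzoxepin-6-yl]ethyl}-2,2,5a,7-tetramethyl-3-oxoperhydro-1-benzoxepin-7-yl acetate | C=C1CC[C@@H]2OC(C)(C)[C@@H](O[Si](C)(C)C(C)(C)C)CC[C@@]2(C)[C@@H]1CC[C@H]1[C@]2(C)CCC(=O)C(C)(C)O[C@H]2CC[C@@]1(C)OC(C)=O | intermediate
21 | (5aS,6S,7R,9aS)-6-{2-[(3S,5aS,6R,9aS)-3-hydroxy-2,2,5a-trimethyl-7-methylideneperhydro-1-benzoxepin-6-yl]ethyl}-2,2,5a,7-tetramethyl-3-oxoperhydro-1-benzoxepin-7-yl acetate (CNP0148623.1) | C=C1CC[C@@H]2OC(C)(C)[C@@H](O)CC[C@@]2(C)[C@@H]1CC[C@H]1[C@]2(C)CCC(=O)C(C)(C)O[C@H]2CC[C@@]1(C)OC(C)=O | target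

**Totals and risks**

Total step count: 12. Longest linear sequence: 12 (7 is made once and enters at steps 4 and 7).

Steps most likely to fail:

1. Step 8. On the large substrate the epoxonium ion may collapse before the C5a′–C6′ bond forms (exo opening to a tetrahydropyran, 1,2-hydride shift, proton loss), or the TMS enol ether may be protodesilylated by adventitious triflic acid, so that the carbocycle never closes. The fallback closes the right-half rings before the union, by the chemistry of step 5, and joins two bicycles; it sets out from 11 and comes back at 17. HF·pyridine frees the C3 hydroxyl of 11 to give the hydroxy ketone F1, and TESCl/imidazole gives the triethylsilyl ether F2. mCPBA (1 equiv, −78 °C) oxidises sulfur to the sulfoxide F3, which on heating (toluene, 80 °C, CaCO3) loses benzenesulfenic acid by syn elimination to give the exo-methylene ketone F4. Cuprate 14, made from 12 as in step 7, adds to F4 at −78 °C; protic quench and brief K2CO3/MeOH equilibration at C6′ give the keto TES ether F5. PPTS/MeOH then removes the TES group faster than the TBS group and delivers 17.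

2. Step 7. The hindered β-branched primary alkyllithium may be protonated before transmetalation, or the mixed phenylthio cuprate may transfer its alkyl group too slowly, so that the vinyl ketone polymerises instead of being alkylated. The fallback uses a sulfone-stabilised carbanion as the nucleophile and removes sulfur later; it sets out from 12 and comes back at 18. Ammonium molybdate/H2O2 (EtOH, 0 °C) oxidises sulfur chemoselectively to the sulfone F6. n-BuLi (THF/DMPU, −78 °C) gives the α-lithio sulfone F7, which undergoes Michael addition to 7, and TMSCl traps the enolate as the TMS enol ether F8. The conditions of step 8 give, through the TMS ether F9, the sulfonyl hydroxy ketone F10, and methyl addition as in step 9 gives the sulfonyl diol F11. Reductive desulfonylation (Na/Hg, Na2HPO4, MeOH, −20 °C) then gives 18.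

3. Step 11. The axial tertiary hydroxyl at C7′, syn-diaxial to the C5a′ methyl, may resist acylation, and forcing conditions may lead to elimination towards the C7′ alkenes. The fallback acylates the metal alkoxide at the moment it is formed; it sets out from 17 and comes back at 20. TMSCl/imidazole gives the C3′ TMS ether F12. MeLi (Et2O, −78 °C) adds with the facial preference of step 9 to give the lithium alkoxide F13, which Ac2O acetylates in the same flask (−78 °C → rt) to the tertiary acetate F14. K2CO3/MeOH removes only the TMS group to give the hydroxy acetate F15, and Dess–Martin oxidation of F15 gives 20.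

**Further compounds**

F1 | step 8 | (3S,5aS,6S,9aS)-3-hydroxy-2,2,5a-trimethyl-6-[(phenylsulfanyl)methyl]perhydro-1-benzoxepin-7-one | O=C1CC[C@@H]2OC(C)(C)[C@@H](O)CC[C@@]2(C)[C@@H]1CSc1ccccc1
F2 | step 8 | (3S,5aS,6S,9aS)-2,2,5a-trimethyl-6-[(phenylsulfanyl)methyl]-3-[(triethylsilyl)oxy]perhydro-1-benzoxepin-7-one | O=C1CC[C@@H]2OC(C)(C)[C@@H](O[Si](CC)(CC)CC)CC[C@@]2(C)[C@@H]1CSc1ccccc1
F3 | step 8 | (3S,5aS,6S,9aS)-6-[(benzenesulfinyl)methyl]-2,2,5a-trimethyl-3-[(triethylsilyl)oxy]perhydro-1-benzoxepin-7-one (mixture at sulfur) | O=C1CC[C@@H]2OC(C)(C)[C@@H](O[Si](CC)(CC)CC)CC[C@@]2(C)[C@@H]1CS(=O)c1ccccc1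
F4 | step 8 | (3S,5aS,9aS)-2,2,5a-trimethyl-6-methylidene-3-[(triethylsilyl)oxy]perhydro-1-benzoxepin-7-one | O=C1CC[C@@H]2OC(C)(C)[C@@H](O[Si](CC)(CC)CC)CC[C@@]2(C)C1=C
F5 | step 8 | C3′-O-triethylsilyl ether of 17 | C=C1CC[C@@H]2OC(C)(C)[C@@H](O[Si](C)(C)C(C)(C)C)CC[C@@]2(C)[C@@H]1CC[C@H]1[C@]2(C)CC[C@H](O[Si](CC)(CC)CC)C(C)(C)O[C@H]2CCC1=O
F6 | step 7 | {[(3S,5aS,6R,9aS)-6-[(benzenesulfonyl)methyl]-2,2,5a-trimethyl-7-methylideneperhydro-1-benzoxepin-3-yl]oxy}(tert-butyl)dimethylsilane | C=C1CC[C@@H]2OC(C)(C)[C@@H](O[Si](C)(C)C(C)(C)C)CC[C@@]2(C)[C@@H]1CS(=O)(=O)c1ccccc1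
F7 | step 7 | α-lithio derivative of sulfone F6 | C=C1CC[C@@H]2OC(C)(C)[C@@H](O[Si](C)(C)C(C)(C)C)CC[C@@]2(C)[C@@H]1C([Li])S(=O)(=O)c1ccccc1
F8 | step 7 | 1-benzenesulfonyl analogue of 15 (TMS enol ether, mixture at the sulfonyl carbon and of E/Z isomers) | C=C1CC[C@@H]2OC(C)(C)[C@@H](O[Si](C)(C)C(C)(C)C)CC[C@@]2(C)[C@@H]1C(S(=O)(=O)c1ccccc1)CC=C(O[Si](C)(C)C)CC[C@@H]1O[C@@]1(C)CC[C@@H]1OC1(C)C
F9 | step 7 | bridge-benzenesulfonyl analogue of 16 (C3′-OTMS, mixture at C6′ and at the sulfonyl carbon) | C=C1CC[C@@H]2OC(C)(C)[C@@H](O[Si](C)(C)C(C)(C)C)CC[C@@]2(C)[C@@H]1C(S(=O)(=O)c1ccccc1)CC1[C@]2(C)CC[C@H](O[Si](C)(C)C)C(C)(C)O[C@H]2CCC1=O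
F10 | step 7 | bridge-benzenesulfonyl analogue of 17 (mixture at the sulfonyl carbon) | C=C1CC[C@@H]2OC(C)(C)[C@@H](O[Si](C)(C)C(C)(C)C)CC[C@@]2(C)[C@@H]1C(S(=O)(=O)c1ccccc1)C[C@H]1[C@]2(C)CC[C@H](O)C(C)(C)O[C@H]2CCC1=O
F11 | step 7 | bridge-benzenesulfonyl analogue of 18 (mixture at the sulfonyl carbon) | C=C1CC[C@@H]2OC(C)(C)[C@@H](O[Si](C)(C)C(C)(C)C)CC[C@@]2(C)[C@@H]1C(S(=O)(=O)c1ccccc1)C[C@H]1[C@]2(C)CC[C@H](O)C(C)(C)O[C@H]2CC[C@@]1(C)O
F12 | step 11 | C3′-O-trimethylsilyl ether of 17 (single C6′ epimer) | C=C1CC[C@@H]2OC(C)(C)[C@@H](O[Si](C)(C)C(C)(C)C)CC[C@@]2(C)[C@@H]1CC[C@H]1[C@]2(C)CC[C@H](O[Si](C)(C)C)C(C)(C)O[C@H]2CCC1=O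
F13 | step 11 | lithium C7′-alkoxide from methyl addition to F12 | C=C1CC[C@@H]2OC(C)(C)[C@@H](O[Si](C)(C)C(C)(C)C)CC[C@@]2(C)[C@@H]1CC[C@H]1[C@]2(C)CC[C@H](O[Si](C)(C)C)C(C)(C)O[C@H]2CC[C@@]1(C)O[Li]
F14 | step 11 | C7′ acetate with C3′-OTMS and C3-OTBS | C=C1CC[C@@H]2OC(C)(C)[C@@H](O[Si](C)(C)C(C)(C)C)CC[C@@]2(C)[C@@H]1CC[C@H]1[C@]2(C)CC[C@H](O[Si](C)(C)C)C(C)(C)O[C@H]2CC[C@@]1(C)OC(C)=O
F15 | step 11 | C7′ acetate with free C3′-OH and C3-OTBS | C=C1CC[C@@H]2OC(C)(C)[C@@H](O[Si](C)(C)C(C)(C)C)CC[C@@]2(C)[C@@H]1CC[C@H]1[C@]2(C)CC[C@H](O)C(C)(C)O[C@H]2CC[C@@]1(C)OC(C)=O
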